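**Plan**
- Ring numbered O1–O2–C3–C4–C5, chain C1′–C15′ counted from C5. C3 carries a methyl, O2 and a CH2 bonded to the carboxyl carbon: the imprint of adding a peroxide oxygen and CO across a methallyl C=C.
- Retrosynthetic cuts, in order: C9′=C10′ (Julia–Kocienski), C7′=C8′ (formyl Wittig), C2′–C3′ (Wittig, then diimide), O2–C3 together with CH2–CO2 (key step), C5–OO (oxetane perhydrolysis), methallyl–C(sp2) (Suzuki–Miyaura).
- Forward: an acyclic C8 dienol goes through epoxide, 1,3-diol and oxetane (a transient ring) to a tertiary hydroperoxide. The only ring of the target, the 1,2-dioxolane, closes in step 8. The chain is then joined as C3′–C7′, C8′–C9′, C10′–C15′, and the ester is hydrolysed last.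
- Stereochemistry: C5 comes from the Sharpless epoxidation, is kept through hydride opening and oxetane closure, and is inverted once in the perhydrolysis. C3 is set relative to C5 in the key step. 7E comes from the stabilised ylide, 9E from the Julia–Kocienski step, and 12Z is bought with (Z)-hex-3-en-1-ol.

Key step: step 8

Remark: 2-(4-bromobutyl)-1,3-dioxolane (19) is assumed to be a catalogue compound; the facial sense of the epoxidation in step 3 is assigned by analogy with nerol.

**Route**

Step 1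
Reactants: 1 but-2-yn-1-ol
Product: 3 (2Z)-3-iodobut-2-en-1-ol, via cyclic alkenylalanate 2 (not isolated)
Conditions: Red-Al, THF, 0 °C→rt; EtOAc; then I2, −78→0 °C; Rochelle salt
Reagents that add atoms: iodine, II
Why: Hydroxyl-directed trans-hydroalumination delivers hydride to C2 and aluminium to C3 inside a five-membered alanate, and iodinolysis of the C–Al bond with retention should give the (Z)-3-iodo allylic alcohol.

Step 2
Reactants: 3 (2Z)-3-iodobut-2-en-1-ol; 4 4,4,5,5-tetramethyl-2-(2-methylprop-2-en-1-yl)-1,3,2-dioxaborolane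
Product: 5 (2Z)-3,5-dimethylhexa-2,5-dien-1-ol
Conditions: Pd(dppf)Cl2 (5 mol %), K2CO3, THF/H2O, 60 °C
Reagents that add atoms: none
Why: Suzuki–Miyaura sp2–sp3 coupling of an alkenyl iodide with an allylic boronate proceeds with retention of alkene geometry, and the symmetric methallyl unit has no α/γ ambiguity, so the methallyl group should end cis to CH2OH.

Step 3
Reactants: 5 (2Z)-3,5-dimethylhexa-2,5-dien-1-ol
Product: 6 [(2R,3S)-3-methyl-3-(2-methylprop-2-en-1-yl)oxiran-2-yl]methanol
Conditions: Ti(OiPr)4 (10 mol %), D-(−)-diethyl tartrate (12 mol %), t-BuOOH, 4 Å MS, CH2Cl2, −20 °C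
Reagents that add atoms: tert-butyl hydroperoxide, CC(C)(C)OO
Why: Sharpless asymmetric epoxidation is hydroxyl-directed, so the isolated 1,1-disubstituted alkene is left alone, and D-(−)-tartrate should deliver oxygen to the face that makes C3 S, the mirror image of the nerol/L-(+)-tartrate outcome.

Step 4
Reactants: 6 [(2R,3S)-3-methyl-3-(2-methylprop-2-en-1-yl)oxiran-2-yl]methanol
Product: 7 (3S)-3,5-dimethylhex-5-ene-1,3-diol
Conditions: Red-Al, THF, 0 °C→rt; Rochelle salt
Reagents that add atoms: none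
Why: Alkoxide-bound aluminium hydride opens the 2,3-epoxy alcohol by intramolecular hydride delivery to C2, the less substituted carbon, so the 1,3-diol should form with the C3–O bond and its S configuration untouched.

Step 5
Reactants: 7 (3S)-3,5-dimethylhex-5-ene-1,3-diol
Product: 9 (2S)-2-methyl-2-(2-methylprop-2-en-1-yl)oxetane, via primary monotosylate 8 (not isolated)
Conditions: n-BuLi (1 equiv), THF, 0 °C; TsCl (1 equiv); n-BuLi (1 equiv), 0→60 °C
Reagents that add atoms: none
Why: One-pot sulfonylation of the primary alkoxide followed by 4-exo-tet Williamson closure by the tertiary alkoxide should give the oxetane with retention, because the tertiary C–O bond is never broken.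

Step 6
Reactants: 9 (2S)-2-methyl-2-(2-methylprop-2-en-1-yl)oxetane; 10 hydrogen peroxide
Product: 11 (3R)-3-hydroperoxy-3,5-dimethylhex-5-en-1-ol
Conditions: anhydrous H2O2 in Et2O (excess), TMSOTf (0.2 equiv), −78→−40 °C
Reagents that add atoms: none
Why: Lewis-acid-promoted perhydrolysis of a 2,2-disubstituted oxetane opens the ring at the tertiary carbon by backside attack of hydrogen peroxide, so C–O is replaced by C–OOH with inversion (S to R); low temperature and excess peroxide are chosen to outrun ionisation and any reaction at the alkene.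

Step 7
Reactants: 11 (3R)-3-hydroperoxy-3,5-dimethylhex-5-en-1-ol
Product: 13 tert-butyl{[(3R)-3-hydroperoxy-3,5-dimethylhex-5-en-1-yl]oxy}diphenylsilane, via bis-silylated peroxide 12 (not isolated)
Conditions: TBDPSCl (2.3 equiv), imidazole, DMF, 0 °C→rt; then K2CO3, MeOH, 0 °C
Reagents that add atoms: tert-butyl(chloro)diphenylsilane, CC(C)(C)[Si](Cl)(c1ccccc1)c1ccccc1
Why: Exhaustive silylation removes the need to discriminate OH from OOH, and the peroxysilane, a silyl derivative of a far more acidic OH, should then be cleaved by mild carbonate methanolysis in the way aryl silyl ethers are cleaved beside alkyl silyl ethers, leaving the primary TBDPS ether.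

Step 8
Reactants: 13 tert-butyl{[(3R)-3-hydroperoxy-3,5-dimethylhex-5-en-1-yl]oxy}diphenylsilane; 14 carbon monoxide; 15 methanol
Product: 16 methyl 2-[(3R,5S)-5-{2-[tert-butyl(diphenyl)silyl]oxyethyl}-3,5-dimethyl-1,2-dioxolan-3-yl]acetate
Conditions: Pd(OCOCF3)2 (10 mol %), p-benzoquinone (2 equiv), CO (1 atm), MeOH/CH2Cl2 1:1, 0 °C→rt, slow addition of 13
Reagents that add atoms: none
Why: Proposed new method: Pd(II) binds the 1,1-disubstituted alkene and the hydroperoxide oxygen adds to its internal carbon, forming the O2–C3 bond and a CH2–Pd on a quaternary carbon with no β-hydrogen; CO insertion and methanolysis of the acyl-palladium then form the CH2–CO2Me bond and release Pd(0), which benzoquinone should return to Pd(II) before the hydroperoxide intercepts it. The closest known reactions are the Pd(II)/quinone alkoxycarbonylative cyclisations of alkenols and phenols onto 1,1-disubstituted alkenes, which build an oxygen-bearing quaternary carbon with a CH2CO2Me arm, and the Pd(II) Wacker-type cyclisations of unsaturated hydroperoxides to cyclic peroxides; using a hydroperoxide as the nucleophile under CO is the untested part. The single ring, the 1,2-dioxolane, closes in the 5-exo-trig mode, attack at the terminal CH2 (6-endo) being disfavoured electronically. The new stereocentre C3 is set relative to C5 by substrate control: peroxypalladation is reversible through β-peroxide elimination, and the diastereomer with the bulky CH2–Pd trans to the silyloxyethyl arm and cis to the C5 methyl should be the one drained by CO insertion, giving (3R,5S). The step needs carbonylation to beat reversal (secured by the quaternary β-carbon and the CO atmosphere), the peroxide to beat the arm oxygen as nucleophile (secured by the silyl ether), and 1,3-diastereoselectivity (resting on CH3 versus CH2CH2OSi at C5). The minor C3 epimer is a diastereomer removable by chromatography, and a C2-symmetric bis(oxazoline) ligand on palladium is the lever inside the step if the substrate bias is small.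

Step 9
Reactants: 16 methyl 2-[(3R,5S)-5-{2-[tert-butyl(diphenyl)silyl]oxyethyl}-3,5-dimethyl-1,2-dioxolan-3-yl]acetate
Product: 17 methyl 2-[(3R,5S)-5-(2-hydroxyethyl)-3,5-dimethyl-1,2-dioxolan-3-yl]acetate
Conditions: HF·pyridine, pyridine, THF, 0 °C→rt
Reagents that add atoms: none
Why: Fluoride-mediated desilylation under buffered, non-basic conditions should free the primary alcohol without exposing the β-peroxy ester to base, the di-tertiary peroxide being inert to HF·pyridine.

Step 10
Reactants: 17 methyl 2-[(3R,5S)-5-(2-hydroxyethyl)-3,5-dimethyl-1,2-dioxolan-3-yl]acetate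
Product: 18 methyl 2-[(3R,5R)-3,5-dimethyl-5-(2-oxoethyl)-1,2-dioxolan-3-yl]acetate
Conditions: Dess–Martin periodinane, NaHCO3, CH2Cl2, 0 °C→rt
Reagents that add atoms: none
Why: Dess–Martin oxidation gives the aldehyde under neutral, non-enolising conditions that dialkyl peroxides tolerate; the C5 descriptor becomes R only because the formyl group raises the priority of the arm.

Step 11
Reactants: 19 2-(4-bromobutyl)-1,3-dioxolane
Product: 20 [4-(1,3-dioxolan-2-yl)butyl]triphenylphosphonium bromide
Conditions: PPh3, MeCN, reflux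
Reagents that add atoms: triphenylphosphine, c1ccc(cc1)P(c1ccccc1)c1ccccc1
Why: SN2 quaternisation of triphenylphosphine by a primary bromide under neutral conditions that leave the acetal intact.

Step 12
Reactants: 18 methyl 2-[(3R,5R)-3,5-dimethyl-5-(2-oxoethyl)-1,2-dioxolan-3-yl]acetate; 20 [4-(1,3-dioxolan-2-yl)butyl]triphenylphosphonium bromide
Product: 22 methyl 2-[(3R,5S)-5-[(2Z)-6-(1,3-dioxolan-2-yl)hex-2-en-1-yl]-3,5-dimethyl-1,2-dioxolan-3-yl]acetate, via phosphonium ylide 21 (not isolated)
Conditions: 20, KHMDS, THF, 0 °C; ylide added to 18 at −78 °C, then →0 °C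
Reagents that add atoms: none
Why: Wittig olefination with a salt-free non-stabilised ylide at −78 °C should be faster than enolisation of the aldehyde, peroxy aldehydes being known to survive such ylides at low temperature; the mainly Z geometry is irrelevant because the alkene is saturated next.

Step 13
Reactants: 22 methyl 2-[(3R,5S)-5-[(2Z)-6-(1,3-dioxolan-2-yl)hex-2-en-1-yl]-3,5-dimethyl-1,2-dioxolan-3-yl]acetate
Product: 23 methyl 2-[(3R,5S)-5-[6-(1,3-dioxolan-2-yl)hexyl]-3,5-dimethyl-1,2-dioxolan-3-yl]acetate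
Conditions: dipotassium azodicarboxylate, AcOH, CH2Cl2, 0 °C→rt
Reagents that add atoms: none
Why: Diimide reduction transfers H2 to the unhindered cis-alkene in a concerted syn addition and does not touch O–O bonds, esters or acetals, which makes it the standard reductant for unsaturated peroxides.

Step 14
Reactants: 23 methyl 2-[(3R,5S)-5-[6-(1,3-dioxolan-2-yl)hexyl]-3,5-dimethyl-1,2-dioxolan-3-yl]acetate
Product: 24 methyl 2-[(3R,5S)-3,5-dimethyl-5-(7-oxoheptyl)-1,2-dioxolan-3-yl]acetate
Conditions: 2 M HCl/THF 1:3, rt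
Reagents that add atoms: water, O
Why: Acid-catalysed acetal hydrolysis should unmask the C7′ aldehyde, the tetrasubstituted 1,2-dioxolane and the methyl ester being stable to dilute acid at room temperature.

Step 15
Reactants: 24 methyl 2-[(3R,5S)-3,5-dimethyl-5-(7-oxoheptyl)-1,2-dioxolan-3-yl]acetate
Product: 25 methyl 2-[(3R,5S)-3,5-dimethyl-5-[(7E)-9-oxonon-7-en-1-yl]-1,2-dioxolan-3-yl]acetate
Conditions: Ph3P=CHCHO (1.3 equiv), toluene, 70 °C
Reagents that add atoms: (triphenylphosphoranylidene)acetaldehyde, O=CC=P(c1ccccc1)(c1ccccc1)c1ccccc1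
Why: Wittig reaction with the stabilised formylmethylene ylide should give the (E)-enal under neutral conditions, the aliphatic aldehyde reacting faster than the enal product.

Step 16
Reactants: 26 (3Z)-hex-3-en-1-ol
Product: 27 5-{[(3Z)-hex-3-en-1-yl]sulfanyl}-1-phenyl-1H-tetrazole
Conditions: 1-phenyl-1H-tetrazole-5-thiol, PPh3, DIAD, THF, 0 °C→rt
Reagents that add atoms: 1-phenyl-1H-tetrazole-5-thiol, Sc1nnnn1-c1ccccc1
Why: Mitsunobu thioetherification of a primary alcohol with the acidic tetrazole thiol; the (Z)-alkene takes no part.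

Step 17
Reactants: 27 5-{[(3Z)-hex-3-en-1-yl]sulfanyl}-1-phenyl-1H-tetrazole; 10 hydrogen peroxide
Product: 28 5-{[(3Z)-hex-3-en-1-yl]sulfonyl}-1-phenyl-1H-tetrazole
Conditions: (NH4)6Mo7O24·4H2O (10 mol %), 30% H2O2, EtOH, 0 °C→rt
Reagents that add atoms: none
Why: Molybdate-catalysed sulfide oxidation should reach the sulfone chemoselectively, the unactivated cis-alkene being epoxidised far more slowly.

Step 18
Reactants: 25 methyl 2-[(3R,5S)-3,5-dimethyl-5-[(7E)-9-oxonon-7-en-1-yl]-1,2-dioxolan-3-yl]acetate; 28 5-{[(3Z)-hex-3-en-1-yl]sulfonyl}-1-phenyl-1H-tetrazole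
Product: 30 methyl 2-[(3R,5S)-3,5-dimethyl-5-[(7E,9E,12Z)-pentadeca-7,9,12-trien-1-yl]-1,2-dioxolan-3-yl]acetate, via potassium sulfonyl carbanion 29 (not isolated)
Conditions: 28, KHMDS, DME, −60 °C; then 25, −60 °C→rt
Reagents that add atoms: none
Why: Julia–Kocienski olefination: the metalated phenyltetrazolyl sulfone adds to the enal, and Smiles rearrangement with loss of SO2 and tetrazololate should give the C9′=C10′ alkene with the E preference typical of these sulfones under potassium/DME conditions; premetalation keeps free base away from the ester and the doubly allylic CH2.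

Step 19
Reactants: 30 methyl 2-[(3R,5S)-3,5-dimethyl-5-[(7E,9E,12Z)-pentadeca-7,9,12-trien-1-yl]-1,2-dioxolan-3-yl]acetate
Product: 31 2-[(3R,5S)-3,5-dimethyl-5-[(7E,9E,12Z)-pentadeca-7,9,12-trien-1-yl]-1,2-dioxolan-3-yl]acetic acid
Conditions: LiOH, THF/H2O, 0 °C→rt; then 1 M HCl to pH 3–4, 0 °C
Reagents that add atoms: lithium hydroxide, [Li+].[OH-]
Why: Saponification of the methyl ester by acyl–oxygen cleavage, the usual last step for 1,2-dioxolane-3-acetic acids, should leave the di-tertiary peroxide and the skipped triene intact at 0 °C.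

**Compound list**

1 | but-2-yn-1-ol | CC#CCO | starting material
2 | sodium 2,2-bis(2-methoxyethoxy)-3-methyl-2,5-dihydro-1,2-oxaluminol-2-uide (cyclic alkenylalanate) | CC1=CCO[Al-]1(OCCOC)OCCOC.[Na+] | intermediate (not isolated)
3 | (2Z)-3-iodobut-2-en-1-ol | C/C(I)=C/CO | intermediate
4 | 4,4,5,5-tetramethyl-2-(2-methylprop-2-en-1-yl)-1,3,2-dioxaborolane | CC(=C)CB1OC(C)(C)C(C)(C)O1 | starting material
5 | (2Z)-3,5-dimethylhexa-2,5-dien-1-ol | C/C(CC(C)=C)=C/CO | intermediate
6 | [(2R,3S)-3-methyl-3-(2-methylprop-2-en-1-yl)oxiran-2-yl]methanol | OC[C@H]1O[C@@]1(C)CC(C)=C | intermediate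
7 | (3S)-3,5-dimethylhex-5-ene-1,3-diol | OCC[C@](O)(C)CC(C)=C | intermediate
8 | (3S)-3-hydroxy-3,5-dimethylhex-5-en-1-yl 4-methylbenzenesulfonate | Cc1ccc(cc1)S(=O)(=O)OCC[C@](O)(C)CC(C)=C | intermediate (not isolated)
9 | (2S)-2-methyl-2-(2-methylprop-2-en-1-yl)oxetane | O1CC[C@]1(C)CC(C)=C | intermediate
10 | hydrogen peroxide | OO | starting material
11 | (3R)-3-hydroperoxy-3,5-dimethylhex-5-en-1-ol | OCC[C@@](OO)(C)CC(C)=C | intermediate
12 | tert-butyl{[(3R)-3-{[tert-butyl(diphenyl)silyl]peroxy}-3,5-dimethylhex-5-en-1-yl]oxy}diphenylsilane | CC(C)(C)[Si](c1ccccc1)(c1ccccc1)OCC[C@@](OO[Si](c1ccccc1)(c1ccccc1)C(C)(C)C)(C)CC(C)=C | intermediate (not isolated)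
13 | tert-butyl{[(3R)-3-hydroperoxy-3,5-dimethylhex-5-en-1-yl]oxy}diphenylsilane | CC(C)(C)[Si](c1ccccc1)(c1ccccc1)OCC[C@@](OO)(C)CC(C)=C | intermediate
14 | carbon monoxide | [C-]#[O+] | starting material
15 | methanol | CO | starting material
16 | methyl 2-[(3R,5S)-5-{2-[tert-butyl(diphenyl)silyl]oxyethyl}-3,5-dimethyl-1,2-dioxolan-3-yl]acetate | CC(C)(C)[Si](c1ccccc1)(c1ccccc1)OCC[C@@]1(C)C[C@](C)(CC(=O)OC)OO1 | intermediate
17 | methyl 2-[(3R,5S)-5-(2-hydroxyethyl)-3,5-dimethyl-1,2-dioxolan-3-yl]acetate | OCC[C@@]1(C)C[C@](C)(CC(=O)OC)OO1 | intermediate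
18 | methyl 2-[(3R,5R)-3,5-dimethyl-5-(2-oxoethyl)-1,2-dioxolan-3-yl]acetate | O=CC[C@@]1(C)C[C@](C)(CC(=O)OC)OO1 | intermediate
19 | 2-(4-bromobutyl)-1,3-dioxolane | BrCCCCC1OCCO1 | starting material
20 | [4-(1,3-dioxolan-2-yl)butyl]triphenylphosphonium bromide | [Br-].C1COC(CCCC[P+](c2ccccc2)(c2ccccc2)c2ccccc2)O1 | intermediate
21 | [4-(1,3-dioxolan-2-yl)butylidene]triphenyl-λ5-phosphane | C1COC(CCCC=P(c2ccccc2)(c2ccccc2)c2ccccc2)O1 | intermediate (not isolated)
22 | methyl 2-[(3R,5S)-5-[(2Z)-6-(1,3-dioxolan-2-yl)hex-2-en-1-yl]-3,5-dimethyl-1,2-dioxolan-3-yl]acetate | C1COC(CCC/C=C\C[C@@]2(C)C[C@](C)(CC(=O)OC)OO2)O1 | intermediate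
23 | methyl 2-[(3R,5S)-5-[6-(1,3-dioxolan-2-yl)hexyl]-3,5-dimethyl-1,2-dioxolan-3-yl]acetate | C1COC(CCCCCC[C@@]2(C)C[C@](C)(CC(=O)OC)OO2)O1 | intermediate
24 | methyl 2-[(3R,5S)-3,5-dimethyl-5-(7-oxoheptyl)-1,2-dioxolan-3-yl]acetate | O=CCCCCCC[C@@]1(C)C[C@](C)(CC(=O)OC)OO1 | intermediate
25 | methyl 2-[(3R,5S)-3,5-dimethyl-5-[(7E)-9-oxonon-7-en-1-yl]-1,2-dioxolan-3-yl]acetate | O=C/C=C/CCCCCC[C@@]1(C)C[C@](C)(CC(=O)OC)OO1 | intermediate
26 | (3Z)-hex-3-en-1-ol | CC/C=C\CCO | starting material
27 | 5-{[(3Z)-hex-3-en-1-yl]sulfanyl}-1-phenyl-1H-tetrazole | CC/C=C\CCSc1nnnn1-c1ccccc1 | intermediate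
28 | 5-{[(3Z)-hex-3-en-1-yl]sulfonyl}-1-phenyl-1H-tetrazole | CC/C=C\CCS(=O)(=O)c1nnnn1-c1ccccc1 | intermediate
29 | potassium (3Z)-1-[(1-phenyl-1H-tetrazol-5-yl)sulfonyl]hex-3-en-1-ide | [K+].CC/C=C\C[CH-]S(=O)(=O)c1nnnn1-c1ccccc1 | intermediate (not isolated)
30 | methyl 2-[(3R,5S)-3,5-dimethyl-5-[(7E,9E,12Z)-pentadeca-7,9,12-trien-1-yl]-1,2-dioxolan-3-yl]acetate | CC/C=C\C/C=C/C=C/CCCCCC[C@@]1(C)C[C@](C)(CC(=O)OC)OO1 | intermediate
31 | 2-[(3R,5S)-3,5-dimethyl-5-[(7E,9E,12Z)-pentadeca-7,9,12-trien-1-yl]-1,2-dioxolan-3-yl]acetic acid | CC/C=C\C/C=C/C=C/CCCCCC[C@@]1(C)C[C@](C)(CC(=O)O)OO1 | target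

**Step count and risks**

Total steps: 19. Longest linear sequence: 16 (steps 1–10, 12–15, 18, 19).

1. Step 8 (new method). Palladium may transfer oxygen from the hydroperoxide to CO or to Pd(0) faster than it mediates peroxypalladation, or the 1,3-induction may be weak. The fallback uses known chemistry, sets out from 13 and returns at 16. Ozonolysis of the methallyl C=C of 13 (O3, pyridine, CH2Cl2, −78 °C) should give the β-hydroperoxy ketone, which closes to the cyclic peroxyhemiketal (5S)-5-{2-[tert-butyl(diphenyl)silyl]oxyethyl}-3,5-dimethyl-1,2-dioxolan-3-ol F1. Acid-catalysed exchange with methanol (TsOH, MeOH) converts it into (5S)-5-{2-[tert-butyl(diphenyl)silyl]oxyethyl}-3-methoxy-3,5-dimethyl-1,2-dioxolane F2. TiCl4 in CH2Cl2 at −78 °C ionises F2 to the cyclic peroxycarbenium ion, which 1-methoxy-1-(trimethylsilyloxy)ethene should attack anti to the larger C5 arm to give 16. In this variant the C3–CH2 bond, not the O2–C3 bond, is formed last.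

2. Step 12. The basic ylide may deprotonate the CH2 between the aldehyde and the peroxide-bearing carbon, and β-elimination of the peroxide would open the ring and erase C5 on re-closure. The fallback sets out from 18 and returns at 23. The first olefination is done with the neutral stabilised ylide (triphenylphosphoranylidene)acetaldehyde (toluene, 60 °C), giving methyl 2-[(3R,5S)-3,5-dimethyl-5-[(2E)-4-oxobut-2-en-1-yl]-1,2-dioxolan-3-yl]acetate F3, whose carbonyl is no longer flanked by that acidic CH2. F3 is then treated with the ylide from commercial [2-(1,3-dioxolan-2-yl)ethyl]triphenylphosphonium bromide (KHMDS, THF, −78 °C) to give methyl 2-[(3R,5S)-5-[(2E,4Z)-6-(1,3-dioxolan-2-yl)hexa-2,4-dien-1-yl]-3,5-dimethyl-1,2-dioxolan-3-yl]acetate F4. Excess diimide saturates both alkenes to give 23.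

3. Step 7. The methanolysis may not discriminate cleanly, either removing the primary silyl ether or leaving the peroxysilane. The fallback sets out from 11 and returns at 13, and masks the hydroperoxide orthogonally. 2-Methoxypropene with catalytic PPTS (CH2Cl2, −20 °C) adds to the more nucleophilic OOH to give (3R)-3-[(2-methoxypropan-2-yl)peroxy]-3,5-dimethylhex-5-en-1-ol F5. TBDPSCl/imidazole then gives tert-butyl{[(3R)-3-[(2-methoxypropan-2-yl)peroxy]-3,5-dimethylhex-5-en-1-yl]oxy}diphenylsilane F6. Aqueous acetic acid in THF removes the perketal to give 13.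

**Further compounds**

F1 | step 8 | (5S)-5-{2-[tert-butyl(diphenyl)silyl]oxyethyl}-3,5-dimethyl-1,2-dioxolan-3-ol | CC(C)(C)[Si](c1ccccc1)(c1ccccc1)OCC[C@@]1(C)CC(C)(O)OO1
F2 | step 8 | (5S)-5-{2-[tert-butyl(diphenyl)silyl]oxyethyl}-3-methoxy-3,5-dimethyl-1,2-dioxolane | CC(C)(C)[Si](c1ccccc1)(c1ccccc1)OCC[C@@]1(C)CC(C)(OC)OO1
F3 | step 12 | methyl 2-[(3R,5S)-3,5-dimethyl-5-[(2E)-4-oxobut-2-en-1-yl]-1,2-dioxolan-3-yl]acetate | O=C/C=C/C[C@@]1(C)C[C@](C)(CC(=O)OC)OO1
F4 | step 12 | methyl 2-[(3R,5S)-5-[(2E,4Z)-6-(1,3-dioxolan-2-yl)hexa-2,4-dien-1-yl]-3,5-dimethyl-1,2-dioxolan-3-yl]acetate | C1COC(C/C=C\C=C\C[C@@]2(C)C[C@](C)(CC(=O)OC)OO2)O1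
F5 | step 7 | (3R)-3-[(2-methoxypropan-2-yl)peroxy]-3,5-dimethylhex-5-en-1-ol | OCC[C@@](OOC(C)(C)OC)(C)CC(C)=C
F6 | step 7 | tert-butyl{[(3R)-3-[(2-methoxypropan-2-yl)peroxy]-3,5-dimethylhex-5-en-1-yl]oxy}diphenylsilane | CC(C)(C)[Si](c1ccccc1)(c1ccccc1)OCC[C@@](OOC(C)(C)OC)(C)CC(C)=C
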